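## Analysis of the target

Atom labels used in the text: C1–C3 are the propanoate chain (C3 the ester carbon) and C4 is the isopropenyl carbon. Ring B is C5 (CH bearing isopropenyl), C6 (CH2), C7 (ketone), C8, C9 and C10 (quaternary, bearing CH3 and the chain). Ring C is C8, C9, C11 (C=O), C12 (C–OH), C13 (C–isopropyl) and C14 (C=O). Locants inside compound names are systematic.

Target 20 (C21H26O6) is a six-membered carbocycle (ring B) fused through C8=C9 to a fully substituted 2-hydroxy-1,4-benzoquinone (ring C). The C7 ketone is conjugated with the quinone. There are only two stereocentres, and they are adjacent: the tertiary allylic C5 (S) and the quaternary C10 (S). The C10 methyl is cis to the isopropenyl group, and the C1–C3 chain is trans to it. No third stereocentre exists from which this pair could be relayed, so its absolute configuration has to come from a reagent or catalyst. The hydroxyquinone is acidic, redox-active and open to nucleophiles, so it must be formed late. The isopropenyl group rules out hydrogenation, peracids and strong acid, and the methyl ester rules out organolithium reagents and excess strong base. The hard parts are the vicinal quaternary/tertiary pair next to the ring fusion and the regiodefined oxygen pattern (C7, C11, C12, C14) around a ring C with no free position. The strategy rests on the C10–C5 bond of ring B: with C1 trans to isopropenyl it is the imprint of the α,β-double bond of an (E)-2-methyl enal (C10 the α-carbon, C5 the β-carbon). The remaining ring-B carbons C6–C9 are then a butadiene whose oxygen sits at C9, where ring C later needs a carbonyl.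

## Retrosynthetic reasoning

**C7 ketone (20 ⇒ 19 ⇒ 18).** The C7 carbonyl is taken back to a carbinol (19) and its silyl ether (18). C7 is kept at the alcohol level while ring C is built so that C9 is the only electrophilic ring-B carbonyl. A C7 ketone would be less hindered than C9 and would draw the ring-closing aldol to the wrong carbon. The forward steps are a desilylation and an oxidation of a carbinol next to a quinone.

**C11 oxygen (18 ⇒ 17).** The C11–O bond is cut, leaving resorcinol 17 with hydroxyls at C12 and C14. C11 is its only unsubstituted ring carbon and is para to the C14 hydroxyl, so a radical phenol oxidation can only deliver the 11,14-quinone with the C12 hydroxyl kept.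

**Ring C (17 ⇒ 16).** The C9–C11 bond is cut in the aldol sense, and the aromatic ring is unfolded to triketone 16. The cut is placed there because C11 is the only unsubstituted carbon of ring C and C9 already carries a ketone in ring B. The forward step is a six-membered aldol addition, dehydration and enolisation.

**Side chain of ring C (16 ⇒ 14 ⇒ 13).** The C13–C12 bond is cut (an acetyl unit, via bis-silyl dienol ether 15), then the C8–C14 bond (an isovaleryl unit on ketone 13). Both are acylations of enol derivatives, and C8 is the only enolisable position of 13 because C10 is quaternary. The forward reactions must avoid strong base because of the methyl ester.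

**C7 oxygen (13 ⇒ 12 ⇒ 10).** The C7–O bond is cut back to enone 10. The enone β-carbon is exactly C7, so a conjugate borylation and C–B oxidation (via boronate 11) place the oxygen without touching the isolated alkene or the ester.

**Enone and chain (10 ⇒ 9 ⇒ 8 ⇒ 7 ⇒ 6).** The C9 carbonyl comes from allylic alcohol 9 and its silyl ether 8. The C1–C3 chain comes from enoate 7 by conjugate reduction, and 7 from aldehyde 6 by a two-carbon phosphonate olefination that cuts C1=C2. The formyl group of 6 sits on the quaternary carbon, so it cannot epimerise.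

**Ring B (6 ⇒ 3 + 5).** C9–C10 and C5–C6 are cut together. This is the only disconnection that removes both stereocentres at once and turns their relative configuration into an alkene geometry. The forward cycloaddition must control enantioface, ortho regiochemistry and the choice of the α,β-alkene of dienal 3 over its γ,δ-alkene.

**Precursors (3 ⇒ 1 + 2; 5 ⇒ 4).** The C5=C10 bond of 3 is cut to methacrolein 1 and ylide 2, which fixes the E geometry. Silyloxydiene 5 is the silyl dienol ether of crotonaldehyde 4.

## Alternatives that were turned down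

**Alternative 1:** The disconnection cuts C4–C5 and C10–C1 on a preformed aromatic bicycle, so ring C and the C7 oxygen come with the naphthalene. In the forward key step, naphthyl oxazoline A2 takes up isopropenyllithium A3 at C5, and alkylation at C10 by iodide A4 then gives dihydronaphthalene A1. No ring is formed.
- For: one operation sets both stereocentres. The two groups enter anti, which is the required chain-trans-to-isopropenyl relationship, and the chiral oxazoline sets the absolute sense. Ring C, the isopropyl group and the C7 oxygen (as an enol ether) are present from the start. On convergence and on the number of skeletal bonds still to be made it is stronger than the chosen route.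
- Against: the oxazoline carbon must end as the C10 methyl group. That is a reduction through three oxidation levels at a neopentyl position, in practice via the aldehyde and a hydrazone or thioacetal deoxygenation, which sits badly with the isopropenyl group and the C7 oxygen. A2 is electron-rich, which slows the addition of A3. The C12 and C14 methyl ethers need Lewis-acid cleavage that threatens the isopropenyl group, and the C11 oxidation is still required afterwards. The chain arrives as a silyl ether, three steps from the methyl ester.
- Comparison: the chosen route makes more C–C bonds, but the methyl group arrives as a methyl group and the ester as an ester. Its only unmasking steps are two desilylations and two mild alcohol oxidations.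

**Alternative 2:** The disconnection is C9–C11 of ring C. In the forward key step, base closes triketone A6 by aldol attack of C11 on C9, and dehydration gives resorcinol A5 with C7 as a ketal.
- For: it is a mild, polyketide-type closure that gives the fully substituted ring with the right oxygen pattern. Carrying C7 at the ketone level saves the final desilylation and oxidation, and on that point it is stronger than the chosen route.
- Against: as a strategy it is an end-game. It does not say how the C5/C10 pair is made or how its absolute configuration is set, so the hard part of the target is left to an unspecified synthesis of the ring-B ketone. A β-keto ketal with an acidic C8–H can open to a vinylogous ester under the basic acylation and aldol conditions, and selective mono-ketalisation of an enolisable 1,3-dione is itself not reliable.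
- Comparison: the chosen route uses the same ring closure as its step 12, after the stereodiad has been set by cycloaddition. It takes the C7 oxygen at the alcohol level because that is what enone 10 delivers directly, at the price of two extra late steps.

**Alternative 3:** The disconnection is C8–C14 of ring C, with C9–C11 made beforehand by carbonyl addition. In the forward key step, cyclobutenone A8 undergoes thermal four-electron ring opening and six-electron closure onto C8 to give hydroquinone A7.
- For: the regiochemistry of ring C is built into the four-membered ring. All ring-C oxygens and the isopropyl group arrive in one convergent operation, and the quinone needs only a mild oxidation of the hydroquinone. On ring-C regiocontrol and convergence it is stronger than the chosen route.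
- Against: A8 requires an alkenyl-metal nucleophile at C9, next to the quaternary C10. That excludes the methyl ester, so the chain is carried as a silyl ether and three steps are added at the end. The C12 isopropyl ether must be cleaved in the presence of the isopropenyl group. The ring-B partner with its two stereocentres again has to come from elsewhere.
- Comparison: the chosen route builds ring C linearly in three steps and needs a separate oxidation at C11. In exchange it keeps the ester throughout and solves the stereochemical problem in the same sequence.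

Key step: step 3

**Assumption (remark on the chemistry):** the (S)-diphenylprolinol-derived catalyst is taken to expose the C10-Re/C5-Si face of dienal 3, by analogy with its sense toward 2-methylacrolein under formyl C–H···O binding. If the antipodal adduct forms, the (R)-catalyst is used and nothing else changes.

## Route

Step 1
Reactants: 1 methacrolein (2-methylprop-2-enal); 2 2-(triphenylphosphoranylidene)propanal
Product: 3 (2E)-2,4-dimethylpenta-2,4-dienal
Conditions: 1 (3 equiv), toluene, 90 °C, sealed vessel
Reagents that add atoms: none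
Why: Wittig olefination with a stabilised formyl ylide; the excess of the more reactive aldehyde 1 should stop the reaction at mono-olefination, and a stabilised ylide gives the E alkene (formyl trans to isopropenyl).

Step 2
Reactants: 4 crotonaldehyde ((E)-but-2-enal)
Product: 5 (E)-1-(tert-butyldimethylsilyloxy)buta-1,3-diene
Conditions: TBSOTf, Et3N, Et2O, 0 °C to rt
Reagents that add atoms: tert-butyldimethylsilyl trifluoromethanesulfonate, CC(C)(C)[Si](C)(C)OS(=O)(=O)C(F)(F)F
Why: O-silylation of the formyl group and γ-deprotonation (1,4-elimination) is the standard route to 1-silyloxydienes; the E isomer should predominate, and the Z isomer cannot reach an unstrained s-cis conformation, so it is a spectator in step 3.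

Step 3
Reactants: 3 (2E)-2,4-dimethylpenta-2,4-dienal; 5 (E)-1-(tert-butyldimethylsilyloxy)buta-1,3-diene
Product: 6 (1S,2R,6S)-2-(tert-butyldimethylsilyloxy)-1-methyl-6-(prop-1-en-2-yl)cyclohex-3-ene-1-carbaldehyde
Conditions: 5 (2 equiv), protonated (S)-B-o-tolyl diphenylprolinol oxazaborolidine C24H24BNO·HN(SO2CF3)2 (15 mol %), CH2Cl2, −78 to −40 °C
Reagents that add atoms: none
Why: The protonated oxazaborolidine binds the formyl oxygen of 3 (B–O coordination plus a formyl C–H···O contact) and lowers the LUMO of the C10=C5 bond, and 5 then adds in a concerted, asynchronous [4+2] in which C5–C6 forms ahead of C9–C10. The closest known reaction type is the oxazaborolidinium-catalysed Diels–Alder reaction of 2-methyl-substituted enals with silyloxydienes. Ring B closes by cycloaddition, with both σ-bonds (C9–C10 and C5–C6) formed in the one step. C10 and C5 are set together: suprafacial addition carries the E geometry of 3 into the adduct, so the methyl group ends cis and the formyl group (the future C1) trans to isopropenyl, and the aryl group of the catalyst shields one enal face and so decides the enantiomer. C9 follows from the endo orientation of the formyl group (silyloxy cis to formyl); this centre is erased in step 7, so an exo fraction converges. Ortho regiochemistry follows from the large HOMO coefficient at the unsubstituted terminus of 5 and the large LUMO coefficient at C5 of the activated enal. Reaction at the α,β-bond and not the γ,δ-bond, and with 5 as the diene and not the diene unit of 3, follows from formyl activation, the excess of the electron-rich diene and the low temperature.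

Step 4
Reactants: 6 (1S,2R,6S)-2-(tert-butyldimethylsilyloxy)-1-methyl-6-(prop-1-en-2-yl)cyclohex-3-ene-1-carbaldehyde
Product: 7 methyl (2E)-3-[(1S,2R,6S)-2-(tert-butyldimethylsilyloxy)-1-methyl-6-(prop-1-en-2-yl)cyclohex-3-en-1-yl]prop-2-enoate
Conditions: (MeO)2P(O)CH2CO2Me, NaH, THF, 0 to 50 °C
Reagents that add atoms: trimethyl phosphonoacetate, COC(=O)CP(=O)(OC)OC
Why: Horner–Wadsworth–Emmons olefination; the aldehyde has no α-hydrogen, so it can neither epimerise nor eliminate the β-silyloxy group, and the stabilised phosphonate anion should give the E enoate, which brings in C2, C3 and the ester methoxy group.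

Step 5
Reactants: 7 methyl (2E)-3-[(1S,2R,6S)-2-(tert-butyldimethylsilyloxy)-1-methyl-6-(prop-1-en-2-yl)cyclohex-3-en-1-yl]prop-2-enoate
Product: 8 methyl 3-[(1S,2R,6S)-2-(tert-butyldimethylsilyloxy)-1-methyl-6-(prop-1-en-2-yl)cyclohex-3-en-1-yl]propanoate
Conditions: Mg turnings, MeOH, 0 °C to rt
Reagents that add atoms: none
Why: Dissolving-metal conjugate reduction (electron transfer from Mg to the enoate, protonation by MeOH) should reduce only the conjugated C1=C2 bond; the isolated ring and isopropenyl alkenes and the silyl ether are not electron acceptors, and methanol as solvent keeps the methyl ester.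

Step 6
Reactants: 8 methyl 3-[(1S,2R,6S)-2-(tert-butyldimethylsilyloxy)-1-methyl-6-(prop-1-en-2-yl)cyclohex-3-en-1-yl]propanoate
Product: 9 methyl 3-[(1S,2R,6S)-2-hydroxy-1-methyl-6-(prop-1-en-2-yl)cyclohex-3-en-1-yl]propanoate
Conditions: HF·pyridine, pyridine, THF, 0 °C to rt
Reagents that add atoms: none
Why: Fluoride-driven Si–O cleavage under buffered, weakly acidic conditions, chosen over basic fluoride so that the δ-hydroxy ester is not pushed toward lactonisation; the crude alcohol is taken directly into step 7.

Step 7
Reactants: 9 methyl 3-[(1S,2R,6S)-2-hydroxy-1-methyl-6-(prop-1-en-2-yl)cyclohex-3-en-1-yl]propanoate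
Product: 10 methyl 3-[(1S,6S)-1-methyl-2-oxo-6-(prop-1-en-2-yl)cyclohex-3-en-1-yl]propanoate
Conditions: Dess–Martin periodinane, CH2Cl2, 0 °C to rt
Reagents that add atoms: none
Why: Dess–Martin oxidation of the secondary allylic alcohol to the C9 enone under neutral conditions that leave the isopropenyl group and the ester alone; the C9 stereocentre, which only carried the oxygen, is removed here.

Step 8
Reactants: 10 methyl 3-[(1S,6S)-1-methyl-2-oxo-6-(prop-1-en-2-yl)cyclohex-3-en-1-yl]propanoate
Product: 12 methyl 3-[(1S,4R,6S)-4-hydroxy-1-methyl-2-oxo-6-(prop-1-en-2-yl)cyclohexyl]propanoate, via C7-pinacolboryl ketone 11 (not isolated)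
Conditions: B2pin2, CuCl (5 mol %), NaOt-Bu (10 mol %), DPEphos (5 mol %), MeOH, THF, rt; then NaBO3·4H2O, THF/H2O, rt
Reagents that add atoms: bis(pinacolato)diboron, CC1(C)OB(OC1(C)C)B1OC(C)(C)C(C)(C)O1 (its boron stays only in 11); sodium perborate, [Na+].[O-]OB=O (the C7 oxygen of 12)
Why: Copper-catalysed conjugate borylation of the enone (boryl–copper addition at C7, methanolysis of the enolate) and stereoretentive C–B oxidation give the β-hydroxy ketone without touching the isolated alkene or the ester. Axial attack on the half-chair with isopropenyl pseudo-equatorial should place boron, and hence oxygen, trans to isopropenyl; this centre is removed in step 15, so its configuration does not matter.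

Step 9
Reactants: 12 methyl 3-[(1S,4R,6S)-4-hydroxy-1-methyl-2-oxo-6-(prop-1-en-2-yl)cyclohexyl]propanoate
Product: 13 methyl 3-[(1S,4R,6S)-4-(tert-butyldimethylsilyloxy)-1-methyl-2-oxo-6-(prop-1-en-2-yl)cyclohexyl]propanoate
Conditions: TBSCl, imidazole, DMF, rt
Reagents that add atoms: tert-butyldimethylsilyl chloride, CC(C)(C)[Si](C)(C)Cl
Why: Standard silylation of a secondary alcohol under mildly basic conditions that should not dehydrate the β-hydroxy ketone; it keeps C7 at the alcohol level so that C9 stays the only ring-B carbonyl while ring C is built.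

Step 10
Reactants: 13 methyl 3-[(1S,4R,6S)-4-(tert-butyldimethylsilyloxy)-1-methyl-2-oxo-6-(prop-1-en-2-yl)cyclohexyl]propanoate
Product: 14 methyl 3-[(1S,4R,6S)-4-(tert-butyldimethylsilyloxy)-2-hydroxy-1-methyl-3-(3-methylbutanoyl)-6-(prop-1-en-2-yl)cyclohex-2-en-1-yl]propanoate (β-diketone drawn as its C9 enol)
Conditions: MgBr2·OEt2, i-Pr2NEt, 3-methylbutanoyl chloride, CH2Cl2, 0 °C to rt
Reagents that add atoms: 3-methylbutanoyl chloride, CC(C)CC(=O)Cl
Why: Soft-enolisation Claisen-type C-acylation: MgBr2 activates the C9 ketone so that the amine can deprotonate C8, the only enolisable position because C10 is quaternary, and the magnesium enolate is acylated on carbon to the chelated β-diketone. No strong base is present, so the methyl ester is not enolised; the step brings in C14, C13 and the isopropyl group.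

Step 11
Reactants: 14 methyl 3-[(1S,4R,6S)-4-(tert-butyldimethylsilyloxy)-2-hydroxy-1-methyl-3-(3-methylbutanoyl)-6-(prop-1-en-2-yl)cyclohex-2-en-1-yl]propanoate
Product: 16 methyl 3-[(1S,4R,6S)-4-(tert-butyldimethylsilyloxy)-2-hydroxy-3-[3-hydroxy-2-(propan-2-yl)but-2-enoyl]-1-methyl-6-(prop-1-en-2-yl)cyclohex-2-en-1-yl]propanoate (C8-(2-isopropylacetoacetyl) ketone drawn as a bis-enol), via bis(trimethylsilyl) dienol ether 15 (not isolated)
Conditions: TMSOTf (2.5 equiv), Et3N (3 equiv), Et2O, 0 °C; filtration and concentration under Ar; then AcCl, CH2Cl2, −78 °C to rt; aqueous work-up at pH 5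
Reagents that add atoms: acetyl chloride, CC(=O)Cl; trimethylsilyl trifluoromethanesulfonate, C[Si](C)(C)OS(=O)(=O)C(F)(F)F (its silicon stays only in 15)
Why: Double O-silylation turns the β-diketone into a 1,3-bis(silyloxy)-1,3-diene, whose second enol ether can only form toward C13 because C10 is quaternary. Such dienes are acylated by acid chlorides at the terminal carbon (Mukaiyama-type γ-acylation), here C13, which adds C12 and C11 without strong base; the new C13 centre is epimerisable and disappears on aromatisation.

Step 12
Reactants: 16 methyl 3-[(1S,4R,6S)-4-(tert-butyldimethylsilyloxy)-2-hydroxy-3-[3-hydroxy-2-(propan-2-yl)but-2-enoyl]-1-methyl-6-(prop-1-en-2-yl)cyclohex-2-en-1-yl]propanoate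
Product: 17 methyl 3-[(1S,2S,4R)-4-(tert-butyldimethylsilyloxy)-5,7-dihydroxy-1-methyl-6-(propan-2-yl)-2-(prop-1-en-2-yl)-1,2,3,4-tetrahydronaphthalen-1-yl]propanoate
Conditions: Cs2CO3, MeOH, 0 °C to rt; then AcOH
Reagents that add atoms: none
Why: Polyketide-type aldol aromatisation: the terminal methyl carbon C11 of the side-chain diketone adds as its enolate to the C9 ketone, the only carbonyl within six-membered reach that is not an acyl carbon of the chain, and dehydration and enolisation give the resorcinol. C7 is at the alcohol level and cannot compete as an electrophile, and methanol as solvent keeps the methyl ester.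

Step 13
Reactants: 17 methyl 3-[(1S,2S,4R)-4-(tert-butyldimethylsilyloxy)-5,7-dihydroxy-1-methyl-6-(propan-2-yl)-2-(prop-1-en-2-yl)-1,2,3,4-tetrahydronaphthalen-1-yl]propanoate
Product: 18 methyl 3-[(1S,2S,4R)-4-(tert-butyldimethylsilyloxy)-7-hydroxy-1-methyl-5,8-dioxo-6-(propan-2-yl)-2-(prop-1-en-2-yl)-1,2,3,4,5,8-hexahydronaphthalen-1-yl]propanoate
Conditions: K2[ON(SO3)2] (2.5 equiv), KH2PO4 buffer, acetone/H2O, 0 °C to rt
Reagents that add atoms: potassium nitrosodisulfonate, [K+].[K+].[O]N(S(=O)(=O)[O-])S(=O)(=O)[O-] (the C11 oxygen)
Why: Radical phenol oxidation: hydrogen abstraction from the C14 hydroxyl, coupling of a second nitrosodisulfonate radical at C11 (the only unsubstituted ring carbon, para to that hydroxyl) and loss of imidodisulfonate give the 11,14-quinone. The C12 hydroxyl is kept as the hydroxyl of the hydroxyquinone, and the alkene, ester and silyl ether are inert to this oxidant.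

Step 14
Reactants: 18 methyl 3-[(1S,2S,4R)-4-(tert-butyldimethylsilyloxy)-7-hydroxy-1-methyl-5,8-dioxo-6-(propan-2-yl)-2-(prop-1-en-2-yl)-1,2,3,4,5,8-hexahydronaphthalen-1-yl]propanoate
Product: 19 methyl 3-[(1S,2S,4R)-4,7-dihydroxy-1-methyl-5,8-dioxo-6-(propan-2-yl)-2-(prop-1-en-2-yl)-1,2,3,4,5,8-hexahydronaphthalen-1-yl]propanoate
Conditions: HF·pyridine, THF, 0 °C to rt
Reagents that add atoms: none
Why: Fluoride-driven cleavage of the secondary silyl ether; the weakly acidic medium should be tolerated by the hydroxyquinone, the ester and the isopropenyl group, and a carbinol next to a quinone ring is a stable arrangement.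

Step 15
Reactants: 19 methyl 3-[(1S,2S,4R)-4,7-dihydroxy-1-methyl-5,8-dioxo-6-(propan-2-yl)-2-(prop-1-en-2-yl)-1,2,3,4,5,8-hexahydronaphthalen-1-yl]propanoate
Product: 20 methyl 3-[(1S,2S)-7-hydroxy-1-methyl-4,5,8-trioxo-6-(propan-2-yl)-2-(prop-1-en-2-yl)-1,2,3,4,5,8-hexahydronaphthalen-1-yl]propanoate
Conditions: Dess–Martin periodinane, CH2Cl2, 0 °C to rt
Reagents that add atoms: none
Why: Dess–Martin oxidation of the secondary carbinol next to the quinone ring to the C7 ketone; the quinone is already at its highest oxidation level, and the neutral, non-nucleophilic conditions spare the isopropenyl group and the ester. C5 is β to the new ketone and not enolisable, so the stereodiad is untouched.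

## Compound list

1 | methacrolein (2-methylprop-2-enal) | C=C(C)C=O | starting material
2 | 2-(triphenylphosphoranylidene)propanal | CC(C=O)=P(c1ccccc1)(c1ccccc1)c1ccccc1 | starting material
3 | (2E)-2,4-dimethylpenta-2,4-dienal | C=C(C)/C=C(\C)C=O | intermediate
4 | crotonaldehyde ((E)-but-2-enal) | C/C=C/C=O | starting material
5 | (E)-1-(tert-butyldimethylsilyloxy)buta-1,3-diene | C=C/C=C/O[Si](C)(C)C(C)(C)C | intermediate
6 | (1S,2R,6S)-2-(tert-butyldimethylsilyloxy)-1-methyl-6-(prop-1-en-2-yl)cyclohex-3-ene-1-carbaldehyde | C=C(C)[C@@H]1CC=C[C@@H](O[Si](C)(C)C(C)(C)C)[C@@]1(C)C=O | intermediate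
7 | methyl (2E)-3-[(1S,2R,6S)-2-(tert-butyldimethylsilyloxy)-1-methyl-6-(prop-1-en-2-yl)cyclohex-3-en-1-yl]prop-2-enoate | C=C(C)[C@@H]1CC=C[C@@H](O[Si](C)(C)C(C)(C)C)[C@@]1(C)/C=C/C(=O)OC | intermediate
8 | methyl 3-[(1S,2R,6S)-2-(tert-butyldimethylsilyloxy)-1-methyl-6-(prop-1-en-2-yl)cyclohex-3-en-1-yl]propanoate | C=C(C)[C@@H]1CC=C[C@@H](O[Si](C)(C)C(C)(C)C)[C@@]1(C)CCC(=O)OC | intermediate
9 | methyl 3-[(1S,2R,6S)-2-hydroxy-1-methyl-6-(prop-1-en-2-yl)cyclohex-3-en-1-yl]propanoate | C=C(C)[C@@H]1CC=C[C@@H](O)[C@@]1(C)CCC(=O)OC | intermediate
10 | methyl 3-[(1S,6S)-1-methyl-2-oxo-6-(prop-1-en-2-yl)cyclohex-3-en-1-yl]propanoate | C=C(C)[C@@H]1CC=CC(=O)[C@@]1(C)CCC(=O)OC | intermediate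
11 | methyl 3-[(1S,4R,6S)-1-methyl-2-oxo-6-(prop-1-en-2-yl)-4-(4,4,5,5-tetramethyl-1,3,2-dioxaborolan-2-yl)cyclohexyl]propanoate (boron trans to isopropenyl) | C=C(C)[C@@H]1C[C@@H](B2OC(C)(C)C(C)(C)O2)CC(=O)[C@@]1(C)CCC(=O)OC | intermediate (not isolated)
12 | methyl 3-[(1S,4R,6S)-4-hydroxy-1-methyl-2-oxo-6-(prop-1-en-2-yl)cyclohexyl]propanoate | C=C(C)[C@@H]1C[C@@H](O)CC(=O)[C@@]1(C)CCC(=O)OC | intermediate
13 | methyl 3-[(1S,4R,6S)-4-(tert-butyldimethylsilyloxy)-1-methyl-2-oxo-6-(prop-1-en-2-yl)cyclohexyl]propanoate | C=C(C)[C@@H]1C[C@@H](O[Si](C)(C)C(C)(C)C)CC(=O)[C@@]1(C)CCC(=O)OC | intermediate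
14 | methyl 3-[(1S,4R,6S)-4-(tert-butyldimethylsilyloxy)-2-hydroxy-1-methyl-3-(3-methylbutanoyl)-6-(prop-1-en-2-yl)cyclohex-2-en-1-yl]propanoate (enol form of the β-diketone) | C=C(C)[C@@H]1C[C@@H](O[Si](C)(C)C(C)(C)C)C(C(=O)CC(C)C)=C(O)[C@@]1(C)CCC(=O)OC | intermediate
15 | methyl 3-[(1S,4R,6S)-4-(tert-butyldimethylsilyloxy)-1-methyl-3-[(1Z)-3-methyl-1-(trimethylsilyloxy)but-1-en-1-yl]-6-(prop-1-en-2-yl)-2-(trimethylsilyloxy)cyclohex-2-en-1-yl]propanoate | C=C(C)[C@@H]1C[C@@H](O[Si](C)(C)C(C)(C)C)C(/C(O[Si](C)(C)C)=C/C(C)C)=C(O[Si](C)(C)C)[C@@]1(C)CCC(=O)OC | intermediate (not isolated)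
16 | methyl 3-[(1S,4R,6S)-4-(tert-butyldimethylsilyloxy)-2-hydroxy-3-[3-hydroxy-2-(propan-2-yl)but-2-enoyl]-1-methyl-6-(prop-1-en-2-yl)cyclohex-2-en-1-yl]propanoate (one enol tautomer of the triketone) | C=C(C)[C@@H]1C[C@@H](O[Si](C)(C)C(C)(C)C)C(C(=O)C(C(C)C)=C(C)O)=C(O)[C@@]1(C)CCC(=O)OC | intermediate
17 | methyl 3-[(1S,2S,4R)-4-(tert-butyldimethylsilyloxy)-5,7-dihydroxy-1-methyl-6-(propan-2-yl)-2-(prop-1-en-2-yl)-1,2,3,4-tetrahydronaphthalen-1-yl]propanoate | C=C(C)[C@@H]1C[C@@H](O[Si](C)(C)C(C)(C)C)c2c(O)c(C(C)C)c(O)cc2[C@@]1(C)CCC(=O)OC | intermediate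
18 | methyl 3-[(1S,2S,4R)-4-(tert-butyldimethylsilyloxy)-7-hydroxy-1-methyl-5,8-dioxo-6-(propan-2-yl)-2-(prop-1-en-2-yl)-1,2,3,4,5,8-hexahydronaphthalen-1-yl]propanoate | C=C(C)[C@@H]1C[C@@H](O[Si](C)(C)C(C)(C)C)C2=C(C(=O)C(O)=C(C(C)C)C2=O)[C@@]1(C)CCC(=O)OC | intermediate
19 | methyl 3-[(1S,2S,4R)-4,7-dihydroxy-1-methyl-5,8-dioxo-6-(propan-2-yl)-2-(prop-1-en-2-yl)-1,2,3,4,5,8-hexahydronaphthalen-1-yl]propanoate | C=C(C)[C@@H]1C[C@@H](O)C2=C(C(=O)C(O)=C(C(C)C)C2=O)[C@@]1(C)CCC(=O)OC | intermediate
20 | methyl 3-[(1S,2S)-7-hydroxy-1-methyl-4,5,8-trioxo-6-(propan-2-yl)-2-(prop-1-en-2-yl)-1,2,3,4,5,8-hexahydronaphthalen-1-yl]propanoate | C=C(C)[C@@H]1CC(=O)C2=C(C(=O)C(O)=C(C(C)C)C2=O)[C@@]1(C)CCC(=O)OC | target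

## Step count and least certain steps

Total step count: 15. Longest linear sequence: 14 steps (step 1, then steps 3–15, from methacrolein 1). Step 2 is a one-step side branch.

**Step 3 (key step).** The most likely failure is low conversion or poor facial selectivity. Dienal 3 is β-substituted as well as α-methylated, so it is more hindered and less electrophilic than the 2-substituted acroleins on which this catalysis is best established. The strong acid can also consume diene 5 by protodesilylation or by vinylogous Mukaiyama aldol addition to the activated formyl group. The fallback moves the stereocontrol from the catalyst to the diene; it sets out from 4 and 3 and comes back at 9.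
- O-Acylation of the potassium dienolate of 4 (KOt-Bu, THF, −78 °C) with (2S)-methoxy(phenyl)acetyl chloride gives (E)-buta-1,3-dien-1-yl (2S)-methoxy(phenyl)acetate F1. The antipode of the acid is chosen by the same facial criterion as the catalyst.
- BF3·OEt2-promoted cycloaddition of F1 to 3 gives the mandelate analogue of 6, F2, with the aryl group of the ester shielding one diene face.
- Olefination with trimethyl phosphonoacetate under LiCl/DBU gives the mandelate analogue of 7, F3.
- Mg in MeOH, then K2CO3 in the same methanol, reduces the enoate and removes the auxiliary by transesterification to give 9. The large excess of methanol holds the δ-hydroxy ester open.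

**Step 6.** The most likely failure is lactonisation. The freed C9 hydroxyl is cis to the chain and five atoms from the ester carbonyl, so a δ-lactone can form and would block the oxidation of step 7. The fallback changes the order so that the free alcohol only exists next to the E enoate, which cannot reach it; it sets out from 7 and comes back at 13.
- HF·pyridine on 7 gives methyl (2E)-3-[(1S,2R,6S)-2-hydroxy-1-methyl-6-(prop-1-en-2-yl)cyclohex-3-en-1-yl]prop-2-enoate F4.
- Dess–Martin oxidation gives the enone–enoate F5.
- Copper-catalysed borylation (B2pin2, CuCl, NaOt-Bu, DPEphos, MeOH) and NaBO3 oxidation give the C7-hydroxy ketone enoate F6. Borylation should occur at the unhindered enone β-carbon C7 and not at the neopentyl enoate β-carbon C1.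
- TBSCl/imidazole gives its silyl ether F7.
- Conjugate reduction of the enoate with a ligated copper hydride (Cu(OAc)2, 1,2-bis(diphenylphosphino)benzene, polymethylhydrosiloxane, t-BuOH), which spares the saturated ketone, gives 13.

**Step 10.** The most likely failure is β-elimination of the C7 silyloxy group from the C8 magnesium enolate at room temperature, or acylation on oxygen. The fallback makes the C8–C14 bond by aldol addition and oxidation; it sets out from 13 and comes back at 14.
- The lithium enolate of 13 (LiHMDS, THF, −78 °C) is added to 3-methylbutanal to give the C8-(1-hydroxy-3-methylbutyl) ketone F8, a mixture at C8 and C14 that converges.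
- Dess–Martin oxidation gives 14.

**Step 11.** The most likely failure is incomplete γ-silylation, which would lead to acetylation on oxygen or at C8. The C7 silyl ether of 15 is also allylic to a silyl enol ether and may ionise under TMSOTf. The fallback uses polyanion chemistry, which becomes possible once the ester is a carboxylate; it sets out from 14 and comes back at 17.
- LiOH in THF/H2O gives the carboxylic acid of 14, F9.
- LDA (3.3 equiv) forms the carboxylate–diketonate–C13 trianion. A carboxylate α-position is far less acidic than an ester α-position. N-Methoxy-N-methylacetamide acylates the trianion at C13 to give the triketo acid F10.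
- Aqueous KOH closes ring C to the resorcinol acid F11.
- Trimethylsilyldiazomethane in MeOH/toluene at 0 °C esterifies the carboxylic acid selectively over the phenols and gives 17.

**Step 13.** The most likely failure is slow radical coupling at C11, which is flanked by the C12 hydroxyl and by C9 with the quaternary C10 beside it. Oxidative oligomerisation of the electron-rich resorcinol could then take over. The fallback introduces the C11 oxygen by ionic chemistry; it sets out from 17 and comes back at 18.
- Magnesium-mediated ortho-formylation (MgCl2, Et3N, paraformaldehyde, THF) can only occur at C11 and gives the C11 aldehyde F12.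
- Dakin oxidation (aqueous H2O2, Na2CO3, THF, 0 °C) gives the 11,12,14-triol F13, which autoxidises in air to 18.

## Further compounds

F1 | step 3 | (E)-buta-1,3-dien-1-yl (2S)-methoxy(phenyl)acetate | C=C/C=C/OC(=O)[C@@H](OC)c1ccccc1
F2 | step 3 | mandelate analogue of 6: (2S)-methoxy(phenyl)acetate ester at C9, formyl at C10 | C=C(C)[C@@H]1CC=C[C@@H](OC(=O)[C@@H](OC)c2ccccc2)[C@@]1(C)C=O
F3 | step 3 | mandelate analogue of 7: (2S)-methoxy(phenyl)acetate ester at C9, (E)-methyl propenoate at C10 | C=C(C)[C@@H]1CC=C[C@@H](OC(=O)[C@@H](OC)c2ccccc2)[C@@]1(C)/C=C/C(=O)OC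
F4 | step 6 | methyl (2E)-3-[(1S,2R,6S)-2-hydroxy-1-methyl-6-(prop-1-en-2-yl)cyclohex-3-en-1-yl]prop-2-enoate | C=C(C)[C@@H]1CC=C[C@@H](O)[C@@]1(C)/C=C/C(=O)OC
F5 | step 6 | methyl (2E)-3-[(1S,6S)-1-methyl-2-oxo-6-(prop-1-en-2-yl)cyclohex-3-en-1-yl]prop-2-enoate | C=C(C)[C@@H]1CC=CC(=O)[C@@]1(C)/C=C/C(=O)OC
F6 | step 6 | methyl (2E)-3-[(1S,4R,6S)-4-hydroxy-1-methyl-2-oxo-6-(prop-1-en-2-yl)cyclohexyl]prop-2-enoate | C=C(C)[C@@H]1C[C@@H](O)CC(=O)[C@@]1(C)/C=C/C(=O)OC
F7 | step 6 | methyl (2E)-3-[(1S,4R,6S)-4-(tert-butyldimethylsilyloxy)-1-methyl-2-oxo-6-(prop-1-en-2-yl)cyclohexyl]prop-2-enoate | C=C(C)[C@@H]1C[C@@H](O[Si](C)(C)C(C)(C)C)CC(=O)[C@@]1(C)/C=C/C(=O)OC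
F8 | step 10 | C8-(1-hydroxy-3-methylbutyl) derivative of 13 (C8 and C14 configurations undefined) | C=C(C)[C@@H]1C[C@@H](O[Si](C)(C)C(C)(C)C)C(C(O)CC(C)C)C(=O)[C@@]1(C)CCC(=O)OC
F9 | step 11 | carboxylic acid of 14 (enol form) | C=C(C)[C@@H]1C[C@@H](O[Si](C)(C)C(C)(C)C)C(C(=O)CC(C)C)=C(O)[C@@]1(C)CCC(=O)O
F10 | step 11 | carboxylic acid of 16 (bis-enol form) | C=C(C)[C@@H]1C[C@@H](O[Si](C)(C)C(C)(C)C)C(C(=O)C(C(C)C)=C(C)O)=C(O)[C@@]1(C)CCC(=O)O
F11 | step 11 | carboxylic acid of 17 | C=C(C)[C@@H]1C[C@@H](O[Si](C)(C)C(C)(C)C)c2c(O)c(C(C)C)c(O)cc2[C@@]1(C)CCC(=O)O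
F12 | step 13 | C11-formyl derivative of 17 | C=C(C)[C@@H]1C[C@@H](O[Si](C)(C)C(C)(C)C)c2c(O)c(C(C)C)c(O)c(C=O)c2[C@@]1(C)CCC(=O)OC
F13 | step 13 | C11-hydroxy derivative of 17 (11,12,14-triol) | C=C(C)[C@@H]1C[C@@H](O[Si](C)(C)C(C)(C)C)c2c(O)c(C(C)C)c(O)c(O)c2[C@@]1(C)CCC(=O)OC
A1 | alternative 1 | 1-(3-silyloxypropyl)-2-isopropenyl-1-oxazolinyl-4,5,7-trimethoxy-6-isopropyl-1,2-dihydronaphthalene | C=C(C)[C@@H]1C=C(OC)c2c(OC)c(C(C)C)c(OC)cc2[C@@]1(C3=N[C@H](C(C)(C)C)CO3)CCCO[Si](C)(C)C(C)(C)C
A2 | alternative 1 | 4-tert-butyl-2-[4,5,7-trimethoxy-6-(propan-2-yl)naphthalen-1-yl]-4,5-dihydro-1,3-oxazole | c1(C2=N[C@H](C(C)(C)C)CO2)ccc(OC)c2c(OC)c(C(C)C)c(OC)cc12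
A3 | alternative 1 | isopropenyllithium | [Li]C(C)=C
A4 | alternative 1 | tert-butyl(3-iodopropoxy)dimethylsilane | CC(C)(C)[Si](C)(C)OCCCI
A5 | alternative 2 | ring-C resorcinol with C7 ethylene ketal | C=C(C)[C@@H]1CC2(OCCO2)c2c(O)c(C(C)C)c(O)cc2[C@@]1(C)CCC(=O)OC
A6 | alternative 2 | C8-(2-isopropylacetoacetyl) C7-ketal ring-B ketone (C9 enol form) | C=C(C)[C@@H]1CC2(OCCO2)C(C(=O)C(C(C)C)C(C)=O)=C(O)[C@@]1(C)CCC(=O)OC
A7 | alternative 3 | ring-C hydroquinone (C12 isopropoxy, C13 isopropyl), C7 ketal, silyl ether chain | C=C(C)[C@@H]1CC2(OCCO2)c2c(O)c(C(C)C)c(OC(C)C)c(O)c2[C@@]1(C)CCCO[Si](C)(C)C(C)(C)C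
A8 | alternative 3 | 4-hydroxy-4-(ring-B cyclohexenyl)-3-isopropoxy-2-isopropylcyclobut-2-enone | C=C(C)[C@@H]1CC2(OCCO2)C=C(C2(O)C(=O)C(C(C)C)=C2OC(C)C)[C@@]1(C)CCCO[Si](C)(C)C(C)(C)C
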